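Retrosynthesis: in 5-henicosyl-1H-pyrrole-2-carbaldehyde both substituents sit next to N1, at C2 and C5. The C3–C4 bond opposite nitrogen is therefore the only pyrrole ring bond between two bare CH atoms, and it is made by joining two terminal vinyl groups.
The aromatic ring is traced back to a 1-tosyl-2,5-dihydropyrrole-2-carbaldehyde, where loss of p-toluenesulfinic acid across N1–C2 supplies the missing unsaturation. The aldehyde is traced back to the 2-hydroxymethyl-3-pyrroline.
The only ring is formed once, as that 3-pyrroline, by ring-closing metathesis of an N-tosylamine with two alpha-branched allyl arms: a 1-hydroxybut-3-en-2-yl arm and a tetracos-1-en-3-yl arm. It is aromatised in the last step.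
The crowded second C–N bond is made by regioretentive rhodium-catalysed allylic amination of a silyl-protected branched carbonate with N-tosyl-tetracos-1-en-3-amine. Palladium-catalysed opening of butadiene monoxide is kept in reserve, because a hindered sulfonamide may attack the far allyl terminus.
The sulfonamide comes from 1-docosanol through docosanal, its tosylamide/sulfinate adduct and vinylmagnesium bromide. The carbonate comes from (tert-butyldimethylsilyloxy)acetaldehyde, the same Grignard reagent and methyl chloroformate.
Key step: step 7

Remark: the target has no stereocentre, so racemic materials are used, and every sp3 centre made on the way is carried as a racemate or diastereomer mixture, since both ring centres vanish on aromatisation.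

Step 1
Reactants: 1 1-docosanol
Product: 2 docosanal
Conditions: IBX (1.5 equiv), EtOAc, 80 °C
Reagents that add atoms: none
Why: Hypervalent-iodine (IBX) oxidation of a primary alcohol stops at the aldehyde because no water is present to form a hydrate, hot ethyl acetate keeps the waxy C22 chain dissolved while reagent and spent reagent stay insoluble and are filtered off, and no stereocentre is involved.

Step 2
Reactants: 2 docosanal; 3 p-toluenesulfonamide
Product: 4 4-methyl-N-[1-(4-methylbenzenesulfonyl)docosyl]benzenesulfonamide (racemic)
Conditions: sodium p-toluenesulfinate (1.1 equiv), HCO2H, H2O/THF, rt to 40 °C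
Reagents that add atoms: sodium p-toluenesulfinate, Cc1ccc(cc1)S(=O)[O-].[Na+]
Why: Three-component Mannich-type condensation to an alpha-amido sulfone, in which formic acid liberates p-toluenesulfinic acid that traps the transient N-tosyliminium ion, so the enolisable imine is stored as a crystalline adduct whose single new centre is racemic and disappears again in step 3.

Step 3
Reactants: 4 4-methyl-N-[1-(4-methylbenzenesulfonyl)docosyl]benzenesulfonamide; 5 vinylmagnesium bromide
Product: 7 4-methyl-N-(tetracos-1-en-3-yl)benzenesulfonamide (racemic), via N-tosylimine of docosanal 6 (not isolated)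
Conditions: 5 (3 equiv), THF, −40 to 0 °C; aqueous work-up
Reagents that add atoms: none
Why: Base-induced sulfinate elimination followed by 1,2-addition of a Grignard reagent to an N-sulfonylimine, a known way to allylic sulfonamides: the first equivalent of 5 deprotonates N–H and releases 6 only gradually, the strongly activated C=N then captures a second equivalent faster than it tautomerises, and the new allylic centre is formed without control as a racemate because it later becomes sp2 C5 of the pyrrole.

Step 4
Reactants: 8 (tert-butyldimethylsilyloxy)acetaldehyde; 5 vinylmagnesium bromide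
Product: 10 1-[(tert-butyldimethylsilyl)oxy]but-3-en-2-yl methyl carbonate (racemic), via bromomagnesium alkoxide 9 (not isolated)
Conditions: 5 (1.1 equiv), THF, −78 °C; then ClCO2Me (1.5 equiv), −78 to 0 °C
Reagents that add atoms: methyl chloroformate, COC(=O)Cl
Why: 1,2-Addition of a vinyl Grignard reagent to an aldehyde with O-acylation of the magnesium alkoxide 9 in the same flask, where the low temperature and the tight magnesium–oxygen bond hold back O-to-O silyl migration, and the carbinol centre is racemic since no control is needed.

Step 5
Reactants: 7 4-methyl-N-(tetracos-1-en-3-yl)benzenesulfonamide; 10 1-[(tert-butyldimethylsilyl)oxy]but-3-en-2-yl methyl carbonate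
Product: 12 N-{1-[(tert-butyldimethylsilyl)oxy]but-3-en-2-yl}-4-methyl-N-(tetracos-1-en-3-yl)benzenesulfonamide (diastereomer mixture), via lithium sulfonamide 11 (not isolated)
Conditions: LiN(SiMe3)2 (1.05 equiv), THF, 0 °C; then 10 (1.5 equiv), RhCl(PPh3)3 (10 mol %), P(OMe)3 (40 mol %), THF, 30 °C
Reagents that add atoms: none
Why: Regioretentive rhodium-catalysed allylic amination of a secondary allylic carbonate with a lithium sulfonamide, a reaction class already used to join alpha-branched N-tosyl allylamines to branched carbonates: the phosphite-modified monovalent rhodium centre ionises 10 to an enyl (sigma plus pi) species that does not equilibrate and is attacked at the carbon that carried the carbonate, so nitrogen ends on the internal carbon next to CH2OTBS, and since both partners are racemic and the substitution is stereospecific the new centre appears as a mixture of two diastereomers that are both usable.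

Step 6
Reactants: 12 N-{1-[(tert-butyldimethylsilyl)oxy]but-3-en-2-yl}-4-methyl-N-(tetracos-1-en-3-yl)benzenesulfonamide
Product: 13 N-(1-hydroxybut-3-en-2-yl)-4-methyl-N-(tetracos-1-en-3-yl)benzenesulfonamide (diastereomer mixture)
Conditions: Bu4NF (1.2 equiv), THF, 0 °C to rt
Reagents that add atoms: none
Why: Fluoride-induced cleavage of a silyl ether, driven by the strong Si–F bond, leaves the sulfonamide, both vinyl groups and both stereocentres untouched.

Step 7
Reactants: 13 N-(1-hydroxybut-3-en-2-yl)-4-methyl-N-(tetracos-1-en-3-yl)benzenesulfonamide
Product: 14 (5-henicosyl-1-tosyl-2,5-dihydro-1H-pyrrol-2-yl)methanol (cis/trans mixture)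
Conditions: second-generation Grubbs catalyst (H2IMes)(PCy3)Cl2Ru=CHPh (5 mol %), 1,4-benzoquinone (10 mol %), CH2Cl2 (0.01 mol/L), 40 °C, argon sparge
Reagents that add atoms: none
Why: Phosphine loss from the precatalyst gives a 14-electron ruthenium alkylidene that exchanges with one terminal vinyl group of 13 by [2+2] cycloaddition and cycloreversion, and the substrate-bound alkylidene then adds across the second vinyl group of the same molecule to a ruthenacyclobutane whose cycloreversion forms C3=C4 and a ruthenium methylidene that continues the cycle. The closest known reaction type is ring-closing metathesis of N-sulfonyl diallylamines, bis-alpha-branched examples included, to 1-sulfonyl-3-pyrrolines. The one ring closes as a five-membered ring from the nitrogen-centred 1,6-diene, the two internal alkene carbons becoming ring atoms C3 and C4 and the two terminal CH2 groups leaving as ethene, whose escape from the refluxing, sparged solution makes the closure irreversible. No stereocentre is created, and the existing C2 and C5 centres pass through unchanged, so the cis and trans isomers of 14 arise from the two diastereomers of 13. The selectivity needed is ring closure over cross-metathesis oligomerisation and over ruthenium-hydride alkene migration towards nitrogen; it is secured by the non-basic sulfonamide nitrogen that cannot bind ruthenium, by the two alpha substituents and the tosyl group that fold the vinyl arms towards each other, by high dilution, and by benzoquinone as hydride scavenger. The primary hydroxyl group is homoallylic to the alkene and is tolerated by this catalyst.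

Step 8
Reactants: 14 (5-henicosyl-1-tosyl-2,5-dihydro-1H-pyrrol-2-yl)methanol
Product: 15 5-henicosyl-1-tosyl-2,5-dihydro-1H-pyrrole-2-carbaldehyde (diastereomer mixture)
Conditions: Dess–Martin periodinane (1.3 equiv), CH2Cl2, 0 °C to rt
Reagents that add atoms: none
Why: Dess–Martin oxidation converts the primary alcohol into the aldehyde under mild non-aqueous conditions that spare the ring alkene and the sulfonamide, the now epimerisable C2 centre is of no concern, and the sensitive aldehyde is carried on crude.

Step 9
Reactants: 15 5-henicosyl-1-tosyl-2,5-dihydro-1H-pyrrole-2-carbaldehyde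
Product: 17 5-henicosyl-1H-pyrrole-2-carbaldehyde, via 2H-pyrrole tautomer 16 (not isolated)
Conditions: DBU (2 equiv), CH2Cl2, 0 °C to rt
Reagents that add atoms: none
Why: E1cB-type 1,2-elimination of sulfinate from an N-sulfonyl-3-pyrroline bearing a 2-carbonyl group, a known pyrrole-forming aromatisation: DBU removes the C2 proton acidified by the formyl group, the ring alkene and the sulfonamide nitrogen, the resulting dienolate expels p-toluenesulfinate from N1 to give 16, and base-mediated transfer of the C5 proton to nitrogen delivers the aromatic 1H-pyrrole with loss of both stereocentres.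

Compound list
1 | 1-docosanol | CCCCCCCCCCCCCCCCCCCCCCO | starting material
2 | docosanal | CCCCCCCCCCCCCCCCCCCCCC=O | intermediate
3 | p-toluenesulfonamide | Cc1ccc(cc1)S(N)(=O)=O | starting material
4 | 4-methyl-N-[1-(4-methylbenzenesulfonyl)docosyl]benzenesulfonamide (racemic) | CCCCCCCCCCCCCCCCCCCCCC(NS(=O)(=O)c1ccc(C)cc1)S(=O)(=O)c1ccc(C)cc1 | intermediate
5 | vinylmagnesium bromide | C=C[Mg]Br | starting material
6 | (E)-N-docosylidene-4-methylbenzenesulfonamide (N-tosylimine of docosanal, not isolated) | CCCCCCCCCCCCCCCCCCCCC/C=N/S(=O)(=O)c1ccc(C)cc1 | intermediate
7 | 4-methyl-N-(tetracos-1-en-3-yl)benzenesulfonamide (racemic) | CCCCCCCCCCCCCCCCCCCCCC(C=C)NS(=O)(=O)c1ccc(C)cc1 | intermediate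
8 | (tert-butyldimethylsilyloxy)acetaldehyde | CC(C)(C)[Si](C)(C)OCC=O | starting material
9 | bromomagnesium 1-[(tert-butyldimethylsilyl)oxy]but-3-en-2-olate (racemic, not isolated) | CC(C)(C)[Si](C)(C)OCC(C=C)O[Mg]Br | intermediate
10 | 1-[(tert-butyldimethylsilyl)oxy]but-3-en-2-yl methyl carbonate (racemic) | COC(=O)OC(C=C)CO[Si](C)(C)C(C)(C)C | intermediate
11 | lithium salt of 4-methyl-N-(tetracos-1-en-3-yl)benzenesulfonamide (racemic, not isolated) | [Li+].CCCCCCCCCCCCCCCCCCCCCC(C=C)[N-]S(=O)(=O)c1ccc(C)cc1 | intermediate
12 | N-{1-[(tert-butyldimethylsilyl)oxy]but-3-en-2-yl}-4-methyl-N-(tetracos-1-en-3-yl)benzenesulfonamide (diastereomer mixture) | CCCCCCCCCCCCCCCCCCCCCC(C=C)N(C(CO[Si](C)(C)C(C)(C)C)C=C)S(=O)(=O)c1ccc(C)cc1 | intermediate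
13 | N-(1-hydroxybut-3-en-2-yl)-4-methyl-N-(tetracos-1-en-3-yl)benzenesulfonamide (diastereomer mixture) | CCCCCCCCCCCCCCCCCCCCCC(C=C)N(C(CO)C=C)S(=O)(=O)c1ccc(C)cc1 | intermediate
14 | (5-henicosyl-1-tosyl-2,5-dihydro-1H-pyrrol-2-yl)methanol (cis/trans mixture) | CCCCCCCCCCCCCCCCCCCCCC1C=CC(CO)N1S(=O)(=O)c2ccc(C)cc2 | intermediate
15 | 5-henicosyl-1-tosyl-2,5-dihydro-1H-pyrrole-2-carbaldehyde (diastereomer mixture) | CCCCCCCCCCCCCCCCCCCCCC1C=CC(C=O)N1S(=O)(=O)c2ccc(C)cc2 | intermediate
16 | 2-henicosyl-2H-pyrrole-5-carbaldehyde (racemic, not isolated) | CCCCCCCCCCCCCCCCCCCCCC1C=CC(C=O)=N1 | intermediate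
17 | 5-henicosyl-1H-pyrrole-2-carbaldehyde | CCCCCCCCCCCCCCCCCCCCCc1ccc(C=O)[nH]1 | target

Total step count: 9
Longest linear sequence: 8 (steps 1, 2, 3, 5, 6, 7, 8 and 9, from 1-docosanol)

Steps most likely to fail

Step 7.
- Risk: the ruthenium alkylidene may load slowly onto either of the two alpha-branched vinyl groups. That would leave time for hydride-induced alkene migration towards nitrogen and for intermolecular cross-metathesis.
- Fallback: it sets out from 7 and comes back at 17.
- Sulfonamide 7 is N-alkylated with allyl bromide (K2CO3, DMF) to N-allyl-4-methyl-N-(tetracos-1-en-3-yl)benzenesulfonamide F1, whose unbranched allyl arm offers the catalyst an open loading site.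
- Metathesis closure of this less crowded diene should give 2-henicosyl-1-tosyl-2,5-dihydro-1H-pyrrole F2.
- KOtBu in DMSO then expels sulfinate to give 2-henicosyl-1H-pyrrole F3.
- Vilsmeier–Haack formylation (POCl3, DMF; aqueous NaOAc) at the free alpha position gives 17.
- The one-carbon unit is thus introduced by electrophilic substitution after aromatisation, instead of being carried through the ring closure.

Step 5.
- Risk: C–N bond formation between two secondary centres may be sluggish. The rhodium enyl intermediate could then equilibrate, with loss of the branched regioselectivity, and liberated methoxide could cleave the carbonate.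
- Fallback: it sets out from 7 and comes back at 13.
- Compound 7 is treated with commercial butadiene monoxide (C=CC1CO1) in CH2Cl2, using Pd2(dba)3·CHCl3, racemic N,N'-(cyclohexane-1,2-diyl)bis[2-(diphenylphosphanyl)-1-naphthamide] and a catalytic amount of Cs2CO3.
- Zerovalent palladium opens the epoxide to a pi-allyl complex whose alkoxide deprotonates the sulfonamide and guides it by hydrogen bonding to the near allyl terminus.
- This should give 13 directly and makes 10, 12 and step 6 unnecessary. No compound outside the list is made (F0).

Step 3.
- Risk: the Grignard reagent may deprotonate the enolisable sulfonylimine at the alpha carbon. That leads to tautomerisation and self-condensation instead of 1,2-addition.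
- Fallback: it sets out from 2 and comes back at 7.
- Docosanal is condensed with racemic tert-butanesulfinamide (Ti(OEt)4, THF) to (E)-N-docosylidene-2-methylpropane-2-sulfinamide F4, an imine class that tolerates alpha protons.
- Vinylmagnesium bromide in CH2Cl2 at low temperature adds to give 2-methyl-N-(tetracos-1-en-3-yl)propane-2-sulfinamide F5.
- HCl in methanol removes the sulfinyl group and, after basification, gives tetracos-1-en-3-amine F6.
- Tosyl chloride with triethylamine in CH2Cl2 then gives 7.

Further compounds
F1 | step 7 | N-allyl-4-methyl-N-(tetracos-1-en-3-yl)benzenesulfonamide (racemic) | CCCCCCCCCCCCCCCCCCCCCC(C=C)N(CC=C)S(=O)(=O)c1ccc(C)cc1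
F2 | step 7 | 2-henicosyl-1-tosyl-2,5-dihydro-1H-pyrrole (racemic) | CCCCCCCCCCCCCCCCCCCCCC1C=CCN1S(=O)(=O)c2ccc(C)cc2
F3 | step 7 | 2-henicosyl-1H-pyrrole | CCCCCCCCCCCCCCCCCCCCCc1ccc[nH]1
F0 | step 5 | none | none
F4 | step 3 | (E)-N-docosylidene-2-methylpropane-2-sulfinamide (racemic at sulfur) | CCCCCCCCCCCCCCCCCCCCC/C=N/S(=O)C(C)(C)C
F5 | step 3 | 2-methyl-N-(tetracos-1-en-3-yl)propane-2-sulfinamide (racemic, diastereomer mixture) | CCCCCCCCCCCCCCCCCCCCCC(C=C)NS(=O)C(C)(C)C
F6 | step 3 | tetracos-1-en-3-amine (racemic) | CCCCCCCCCCCCCCCCCCCCCC(N)C=C
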